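**Retrosynthetic overview**
1. The target is a (2S)-4',7-dihydroxyflavan joined through C4 (R, 2,4-trans) to C8 of (+)-gallocatechin (2R,3S). Rings D, E and F with their two stereocentres are bought as (+)-gallocatechin.
2. Last disconnection: two O-benzyl groups (hydrogenolysis).
3. Interflavan C4–C8 bond: SN1 arylation of a flavan-4-yl cation by C8 of gallocatechin, with the C2 aryl directing the arene to the trans face.
4. Ring C of the upper unit: retro-[4+2] to an α-methoxy o-quinone methide (from 4-benzyloxy-2-hydroxybenzaldehyde and trimethyl orthoformate) and 4-benzyloxystyrene.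
5. Order of ring formation: rings A and B are bought as arenes, ring C is made by hetero-Diels–Alder cycloaddition, then the flavan is joined to intact gallocatechin.

Assumption: natural (+)-gallocatechin is taken as a purchasable chiral-pool compound, and its excess in step 2 is recovered.

Stereochemical note: C2 of the upper unit is formed racemic in step 1. In step 2 each antipode sets C4 trans to its own C2, and the fixed gallocatechin centres make the two resulting products diastereomers, which are separated. At most half of compound 5 can therefore end up in the target series.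

**Step 1**
Reactants: 1 4-(benzyloxy)-2-hydroxybenzaldehyde; 2 1-(benzyloxy)-4-ethenylbenzene (4-benzyloxystyrene)
Product: 5 rac-7-(benzyloxy)-2-[4-(benzyloxy)phenyl]-4-methoxychromane, via dimethyl acetal 3 (not isolated), via o-quinone methide 4 (not isolated)
Conditions: HC(OMe)3 (2 equiv), 2 (1.5 equiv), Sc(OTf)3 (5 mol %), CH2Cl2, 0 °C → rt
Reagents that add atoms: trimethyl orthoformate, COC(OC)OC
Why: Acetalisation of 1 and loss of methanol give the electron-poor α-methoxy o-quinone methide 4 (reacting as its Sc-bound oxocarbenium form), which undergoes an inverse-electron-demand hetero-Diels–Alder [4+2] cycloaddition with the electron-rich styrene 2, the styrene CH2 bonding to the methide carbon and the benzylic carbon to oxygen, so ring C closes with the aryl at C2 and OMe at C4; C2 and C4 arise racemic and as a cis/trans mixture, which is harmless because C4 is ionised in step 2 and the C2 antipodes are parted there.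

**Step 2**
Reactants: 5 rac-7-(benzyloxy)-2-[4-(benzyloxy)phenyl]-4-methoxychromane; 6 (+)-gallocatechin
Product: 8 (2R,3S)-8-{(2S,4R)-7-(benzyloxy)-2-[4-(benzyloxy)phenyl]chroman-4-yl}-2-(3,4,5-trihydroxyphenyl)chromane-3,5,7-triol, via flavan-4-yl cation 7 (not isolated)
Conditions: 6 (3 equiv), p-TsOH·H2O (10 mol %), 4 Å MS, THF, Ar, 0 °C → rt; Sephadex LH-20 (EtOH), then preparative C18 HPLC
Reagents that add atoms: none
Why: Acid ionises the 2,4-dialkoxybenzylic methyl ether to cation 7, and Friedel–Crafts (SN1) attack by C8 of the phloroglucinol ring D of 6 occurs pseudo-axially on the sofa-shaped cation, anti to the equatorial C2 aryl, so C4 is set 2,4-trans by C2 (substrate control); (2S)-7 gives the (2S,4R) adduct 8 and (2R)-7 the (2R,4S) isomer in about equal amounts, and 8 is isolated by HPLC from that diastereomer, the minor cis and 4→6 isomers and recovered 6, and identified by its small J(3,4) and the CD sign of the C4 chromophore.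

**Step 3**
Reactants: 8 (2R,3S)-8-{(2S,4R)-7-(benzyloxy)-2-[4-(benzyloxy)phenyl]chroman-4-yl}-2-(3,4,5-trihydroxyphenyl)chromane-3,5,7-triol
Product: 9 (2R,3S)-8-[(2S,4R)-7-hydroxy-2-(4-hydroxyphenyl)chroman-4-yl]-2-(3,4,5-trihydroxyphenyl)chromane-3,5,7-triol (target CNP0220331.3)
Conditions: H2 (1 atm), Pd(OH)2/C, THF/MeOH 1:1, rt; filtration under Ar
Reagents that add atoms: none
Why: Catalytic hydrogenolysis cleaves only the two benzyl aryl ethers, the cyclic benzylic C2–O1 bonds and the diarylmethine C4 being inert under these mild conditions, so all four stereocentres are untouched.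

**Compound list**
1 | 4-(benzyloxy)-2-hydroxybenzaldehyde | O=Cc1ccc(OCc2ccccc2)cc1O | starting material
2 | 1-(benzyloxy)-4-ethenylbenzene (4-benzyloxystyrene) | C=Cc1ccc(OCc2ccccc2)cc1 | starting material
3 | 5-(benzyloxy)-2-(dimethoxymethyl)phenol | COC(OC)c1ccc(OCc2ccccc2)cc1O | intermediate
4 | (6E)-3-(benzyloxy)-6-(methoxymethylidene)cyclohexa-2,4-dien-1-one | CO/C=C1\C=CC(OCc2ccccc2)=CC1=O | intermediate
5 | rac-7-(benzyloxy)-2-[4-(benzyloxy)phenyl]-4-methoxychromane (racemic, 2,4-cis/trans mixture) | COC1CC(c2ccc(OCc3ccccc3)cc2)Oc2cc(OCc3ccccc3)ccc12 | intermediate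
6 | (+)-gallocatechin, (2R,3S)-2-(3,4,5-trihydroxyphenyl)chromane-3,5,7-triol | O[C@H]1Cc2c(O)cc(O)cc2O[C@@H]1c1cc(O)c(O)c(O)c1 | starting material
7 | 7-(benzyloxy)-2-[4-(benzyloxy)phenyl]chroman-4-ylium cation (racemic at C2) | [CH+]1CC(c2ccc(OCc3ccccc3)cc2)Oc2cc(OCc3ccccc3)ccc12 | intermediate
8 | (2R,3S)-8-{(2S,4R)-7-(benzyloxy)-2-[4-(benzyloxy)phenyl]chroman-4-yl}-2-(3,4,5-trihydroxyphenyl)chromane-3,5,7-triol | c1ccccc1COc1ccc([C@@H]2C[C@@H](c3c(O)cc(O)c4c3O[C@H](c3cc(O)c(O)c(O)c3)[C@@H](O)C4)c3ccc(OCc4ccccc4)cc3O2)cc1 | intermediate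
9 | (2R,3S)-8-[(2S,4R)-7-hydroxy-2-(4-hydroxyphenyl)chroman-4-yl]-2-(3,4,5-trihydroxyphenyl)chromane-3,5,7-triol | Oc1ccc([C@@H]2C[C@@H](c3c(O)cc(O)c4c3O[C@H](c3cc(O)c(O)c(O)c3)[C@@H](O)C4)c3ccc(O)cc3O2)cc1 | target

**Step count**
Total steps: 3. Longest linear sequence: 3 steps (1 → 5 → 8 → 9).

**Steps most likely to fail, with fallbacks**

Step 2 (highest risk). The cation can attack C6 as well as C8, the trans/cis ratio may be modest, and four or more isomeric hexaphenols must be separated. The fallback sets out from 6 and comes back to the route at 9. The five phenols of 6 are benzylated (BnBr, K2CO3, DMF, rt, Ar) to give (2R,3S)-5,7-bis(benzyloxy)-2-[3,4,5-tris(benzyloxy)phenyl]chroman-3-ol F5. F5 (3 equiv) is coupled with 5 using TMSOTf (0.1 equiv) in CH2Cl2 at −78 → −40 °C; the 5,7-dibenzyloxy ring D reacts essentially only at C8 and the lipophilic diastereomers separate on silica, giving the hepta-O-benzyl (2S,4R) 4→8 dimer F6. Hydrogenolysis of all seven benzyl ethers under the step 3 conditions then gives 9 directly, bypassing 8.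

Step 1. The styrene may polymerise cationically, and the labile product ether may ionise and react further. The fallback sets out from 1 and comes back to the route at 5, making ring C by electrocyclization instead of intermolecular cycloaddition.
- Claisen–Schmidt condensation of 1 with commercial 1-[4-(benzyloxy)phenyl]ethanone (KOH, EtOH, rt) gives (E)-3-[4-(benzyloxy)-2-hydroxyphenyl]-1-[4-(benzyloxy)phenyl]prop-2-en-1-one F1.
- Luche reduction (NaBH4, CeCl3·7H2O, MeOH/THF, 0 °C) gives the allylic alcohol (E)-3-[4-(benzyloxy)-2-hydroxyphenyl]-1-[4-(benzyloxy)phenyl]prop-2-en-1-ol F2.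
- Warming with PPTS in toluene (60 °C) dehydrates F2 to the vinyl o-quinone methide (6Z)-3-(benzyloxy)-6-[(2E)-3-[4-(benzyloxy)phenyl]prop-2-en-1-ylidene]cyclohexa-2,4-dien-1-one F3, which closes by oxa-6π electrocyclization to rac-7-(benzyloxy)-2-[4-(benzyloxy)phenyl]-2H-chromene F4.
- PPTS in MeOH/CH2Cl2 at rt adds methanol across the electron-rich C3=C4 bond (protonation at C3, capture at C4) to give 5.

Step 3. The polyphenol may bind to the catalyst, a benzylic C2–O1 bond may be hydrogenolysed on prolonged exposure, and the pyrogallol ring is air-sensitive on work-up. The fallback sets out from 8 and comes back at 9. It replaces reductive cleavage by Lewis-acid dealkylation with a cation scavenger (BCl3, pentamethylbenzene, CH2Cl2, −78 °C, then MeOH quench), which transfers both benzyl groups to pentamethylbenzene and makes no compound outside the list (F0).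

**Further compounds**
F1 | step 1 | (E)-3-[4-(benzyloxy)-2-hydroxyphenyl]-1-[4-(benzyloxy)phenyl]prop-2-en-1-one | O=C(/C=C/c1ccc(OCc2ccccc2)cc1O)c1ccc(OCc2ccccc2)cc1
F2 | step 1 | (E)-3-[4-(benzyloxy)-2-hydroxyphenyl]-1-[4-(benzyloxy)phenyl]prop-2-en-1-ol (racemic) | OC(/C=C/c1ccc(OCc2ccccc2)cc1O)c1ccc(OCc2ccccc2)cc1
F3 | step 1 | (6Z)-3-(benzyloxy)-6-[(2E)-3-[4-(benzyloxy)phenyl]prop-2-en-1-ylidene]cyclohexa-2,4-dien-1-one | O=C1C=C(OCc2ccccc2)C=C/C1=C/C=C/c1ccc(OCc2ccccc2)cc1
F4 | step 1 | rac-7-(benzyloxy)-2-[4-(benzyloxy)phenyl]-2H-chromene | C1=Cc2ccc(OCc3ccccc3)cc2OC1c1ccc(OCc2ccccc2)cc1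
F5 | step 2 | (2R,3S)-5,7-bis(benzyloxy)-2-[3,4,5-tris(benzyloxy)phenyl]chroman-3-ol | O[C@H]1Cc2c(OCc3ccccc3)cc(OCc3ccccc3)cc2O[C@@H]1c1cc(OCc2ccccc2)c(OCc2ccccc2)c(OCc2ccccc2)c1
F6 | step 2 | (2R,3S)-5,7-bis(benzyloxy)-8-{(2S,4R)-7-(benzyloxy)-2-[4-(benzyloxy)phenyl]chroman-4-yl}-2-[3,4,5-tris(benzyloxy)phenyl]chroman-3-ol | c1ccccc1COc1ccc([C@@H]2C[C@@H](c3c(OCc4ccccc4)cc(OCc4ccccc4)c4c3O[C@H](c3cc(OCc5ccccc5)c(OCc5ccccc5)c(OCc5ccccc5)c3)[C@@H](O)C4)c3ccc(OCc4ccccc4)cc3O2)cc1
F0 | step 3 | none | none
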